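The earlier runs and the new flask come from a simulation from invented constants, noise included.

The winter flask is charged with more Z than Q, and c_Z over c_Q at the charge is 20.0: the units per chain if each Z charged enters a chain and each Q begins one, here called the charge ratio.

in all of them: Z 19 mM
- winter: Q 0.95 mM; the very flask that is asked about, followed so far
- spring: Q 1.9 mM; run made earlier
- flask: Q 0.95 mM; time 30 h

- winter (time / h: E / %, Z / %): 1.00: 2, 97; 2.00: 2, 99; 5.00: 11, 91; 12.0: 28, 78
- spring (time / h: E / %, Z / %): 5.00: 18, 86; 10.0: 36, 66; 15.0: 48, 51; 20.0: 57, 41

(scatter of a reading: 2 percentage points)

- the average divides the monomer in chains by the number of chains begun, living and dead together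
- the earlier runs were read with a standard deviation of 2 percentage points
- the earlier runs do not show the number of chains; that part of a forecast is a guess

- average number of monomer units in a chain (chains begun, living or dead) at 30 h
- part of the Z that has reacted at 30 h

But the runs do not show the number of chains, so the reckoning here guesses: chains begun are frozen at the charged Q, and dp, the degree of polymerisation, is the charge ratio times the share of Z found as E. That share must still be found. At 5.00 h the winter run reads E 11% and the spring run 18%, so the spring run, with more Q, is ahead. Taking time times c_Q as a rough clock, an estimate, the winter flask at 30 h is set beside the spring run at 15.0 h, which reads E 48% and Z 51%. So this reckoning gives dp 9.60 and c 49.0%.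

The forecast, a little higher, gives dp 10 (8 to 14) and c 50% (44% to 56%), and says of its chain count: “This is a guess, since the number of chains was never measured.”

The winter flask gives dp 9.04 and c 47.4%, both inside the forecast's ranges.

    E + G → Z + G, rate k1*[G] as long as [E] is above zero (k = 0.00200 min⁻¹)
    Z + Q → G + E (k = 0.220 L mol⁻¹ min⁻¹)
    G + Z → J (k = 0.0320 L mol⁻¹ min⁻¹)
    Z + G → E + G, rate k4*[G]*[Z] (k = 0.690 L mol⁻¹ min⁻¹)

At 30.0 h the winter flask holds E 45.0% of the Z charged and Q 0.426% of its own charge, and the charge ratio times that E gives dp 9.00. A neighbour flask charged with 76 mM of Z and the same Q has a higher charge ratio, 80.0. At 30.0 h it holds E 26.1% of its Z charged and Q 0% of its own charge, so the same reckoning gives 20.9, above the high end of the forecast's range for the winter flask. That neighbour flask gives dp 20.9 and c 27.3%.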